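**Strategy.** Core numbering: C1 (bridgehead C–OH), C2 (CHO), C3 (dienal), C6 (bridgehead C–Me), C7 (CHOH), C10 (bridge CH2). The bicyclo[4.3.1]decane is cut at C6–C10 and C7–C8 of its cyclohexane ring. A type 2 intramolecular Diels–Alder reaction joins a buta-1,3-dien-2-yl group (C10, C1, C9, C8) to a (Z)-enone (C6=C7) through the tether C2–C5. It closes the six- and seven-membered rings, sets C6 and C7, and relays C2/C3, locked in a trans-fused δ-lactone, to both bridgeheads. The bridgehead alkene C1=C9 is the latent C1 carbinol. The precursor is a trans-4,5-disubstituted δ-valerolactone carrying the dienyl group and the enone arm.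

Key step: step 10

Remark: the phosphoramidite antipode in step 2 is taken to be the one that delivers (3S)-5; locants C1–C10 for the bridged compounds are those defined above (target = 1R,2R,3S,6S,7R).

Step 1
Reactants: 1 tert-butyl but-3-enoate; 2 allyl methyl carbonate
Product: 3 tert-butyl (3E)-5-[(methoxycarbonyl)oxy]pent-3-enoate
Conditions: Hoveyda–Grubbs II (3 mol %), 1,4-benzoquinone (10 mol %), 2 (3 equiv), CH2Cl2, 40 °C
Reagents that add atoms: none
Why: Olefin cross-metathesis of two terminal alkenes should give the E-disubstituted alkene under thermodynamic control, benzoquinone suppressing Ru–H isomerisation into conjugation, and no stereocentre is formed.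

Step 2
Reactants: 3 tert-butyl (3E)-5-[(methoxycarbonyl)oxy]pent-3-enoate; 4 dimethyl malonate
Product: 5 dimethyl 2-[(3S)-1-tert-butoxy-1-oxopent-4-en-3-yl]propanedioate
Conditions: [Ir(cod)Cl]2 (2 mol %), BINOL-derived bis(1-phenylethyl)amine phosphoramidite (4 mol %, antipode giving 3S), TBD (8 mol %), THF, rt
Reagents that add atoms: none
Why: Iridium-catalysed asymmetric allylic alkylation, in which the malonate attacks the cyclometalated Ir π-allyl complex at its substituted terminus (branched product) and the chiral ligand sets the new allylic stereocentre (future C3).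

Step 3
Reactants: 5 dimethyl 2-[(3S)-1-tert-butoxy-1-oxopent-4-en-3-yl]propanedioate
Product: 6 tert-butyl (3S)-3-ethenyl-5-hydroxy-4-(hydroxymethyl)pentanoate
Conditions: LiBH4, THF, MeOH (2 equiv), 0 °C → rt
Reagents that add atoms: none
Why: Chemoselective borohydride reduction should convert the two methyl esters into the 1,3-diol while the hindered tert-butyl ester, the alkene and the existing stereocentre are left untouched.

Step 4
Reactants: 6 tert-butyl (3S)-3-ethenyl-5-hydroxy-4-(hydroxymethyl)pentanoate
Product: 9 (4S,5R)-4-ethenyl-5-(hydroxymethyl)oxan-2-one, via dihydroxy acid 7 (not isolated), via cis lactone 8 (not isolated)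
Conditions: TsOH·H2O (10 mol %), toluene, 80 °C
Reagents that add atoms: none
Why: Acid-mediated tert-butyl ester cleavage and δ-lactonisation with reversible translactonisation between the two diastereotopic hydroxymethyl arms (a dynamic desymmetrisation) should funnel the material into the trans-diequatorial lactone, which sets the future C2 centre relative to C3.

Step 5
Reactants: 10 pentane-2,4-dione
Product: 11 (2Z)-4-oxopent-2-en-2-yl trifluoromethanesulfonate
Conditions: Tf2O, aq. LiOH, toluene, 5 °C
Reagents that add atoms: trifluoromethanesulfonic anhydride, O=S(=O)(OS(=O)(=O)C(F)(F)F)C(F)(F)F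
Why: O-Triflation of the lithium-chelated, U-shaped enolate of the 1,3-diketone should give the Z enol triflate, which fixes the leaving group cis to the acetyl group.

Step 6
Reactants: 9 (4S,5R)-4-ethenyl-5-(hydroxymethyl)oxan-2-one; 11 (2Z)-4-oxopent-2-en-2-yl trifluoromethanesulfonate
Product: 13 (4R,5R)-5-(hydroxymethyl)-4-[(3Z)-3-methyl-5-oxohex-3-en-1-yl]oxan-2-one, via bis-borylated alkylborane 12 (not isolated)
Conditions: 9-BBN (2.2 equiv), THF, 0 °C → rt; then 11, PdCl2(dppf) (5 mol %), AsPh3, Cs2CO3, DMF–H2O, rt
Reagents that add atoms: none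
Why: Anti-Markovnikov hydroboration of the only alkene followed by B-alkyl Suzuki–Miyaura coupling, which proceeds with retention of the triflate geometry, should install the (Z)-trisubstituted enone arm without touching the ring stereocentres (the C4 descriptor changes by CIP priority only).

Step 7
Reactants: 13 (4R,5R)-5-(hydroxymethyl)-4-[(3Z)-3-methyl-5-oxohex-3-en-1-yl]oxan-2-one
Product: 14 (3S,4R)-4-[(3Z)-3-methyl-5-oxohex-3-en-1-yl]-6-oxooxane-3-carbaldehyde
Conditions: Dess–Martin periodinane, CH2Cl2, 0 °C → rt
Reagents that add atoms: none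
Why: Dess–Martin oxidation of the primary alcohol under near-neutral conditions should give the aldehyde, whose α-centre is already the thermodynamically preferred trans one.

Step 8
Reactants: 14 (3S,4R)-4-[(3Z)-3-methyl-5-oxohex-3-en-1-yl]-6-oxooxane-3-carbaldehyde
Product: 15 (4R,5R)-5-ethynyl-4-[(3Z)-3-methyl-5-oxohex-3-en-1-yl]oxan-2-one
Conditions: TMSCHN2 (1.05 equiv), n-BuLi, THF, −78 → 0 °C
Reagents that add atoms: (trimethylsilyl)diazomethane, C[Si](C)(C)C=[N+]=[N-]
Why: Colvin rearrangement, in which the lithiated silyldiazomethane adds to the aldehyde (far more electrophilic at −78 °C than the hindered conjugated ketone or the lactone) and Peterson-type elimination, loss of N2 and 1,2-hydride shift of the alkylidene carbene give the terminal alkyne with the adjacent stereocentre intact.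

Step 9
Reactants: 15 (4R,5R)-5-ethynyl-4-[(3Z)-3-methyl-5-oxohex-3-en-1-yl]oxan-2-one
Product: 16 (4R,5R)-5-(buta-1,3-dien-2-yl)-4-[(3Z)-3-methyl-5-oxohex-3-en-1-yl]oxan-2-one
Conditions: Grubbs II (5 mol %), ethylene (1 atm), CH2Cl2, rt
Reagents that add atoms: ethylene, C=C
Why: Enyne cross-metathesis with ethylene should convert the terminal alkyne into the 2-substituted buta-1,3-diene, the only other alkene being trisubstituted and electron-poor and therefore outside the catalytic cycle.

Step 10
Reactants: 16 (4R,5R)-5-(buta-1,3-dien-2-yl)-4-[(3Z)-3-methyl-5-oxohex-3-en-1-yl]oxan-2-one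
Product: 17 (2R,3R,6S,7R)-7-acetyl-6-methylbicyclo[4.3.1]dec-1(9)-ene trans-fused at C2–C3 to a δ-lactone (C2–CH2–O–CO–CH2–C3)
Conditions: EtAlCl2 (2.2 equiv), CH2Cl2, −78 → −20 °C
Reagents that add atoms: none
Why: Lewis-acid-promoted type 2 intramolecular Diels–Alder reaction (closest known class: 2-substituted butadienes linked through four atoms to an activated alkene, which give bicyclo[4.3.1]dec-1(9)-enes), in which EtAlCl2 on the enone oxygen lowers the LUMO and a concerted, asynchronous [4+2] joins the diene CH2 terminus C10 to the enone β-carbon C6 (the more advanced bond) and the vinyl terminus C8 to the α-carbon C7. The cyclohexene (C1, C9, C8, C7, C6, C10) closes through the usual boat-like six-centre array, and the seven-membered ring (C1–C6 plus C10) closes because the tether links diene C-2 to the dienophile, which enforces the 1,3-bridged mode, places the new C1=C9 alkene at the bridgehead and coincides with the electronically preferred pairing of the nucleophilic CH2 terminus with the β-carbon. C6 and C7 are set by suprafacial addition to the Z-alkene with the tether necessarily endo, so the acetyl group ends trans to the 6-methyl group and cis to C5. The bridgeheads are set relative to C2/C3 by the lactone: the four-atom tether can only arch past the outer (C10) edge of the diene, which requires one sign of the gauche C1–C2–C3–C4 torsion for each diene face, and the trans-fused lactone permits that sign on one face only, the one that leaves the C3 arm exo and pseudo-equatorial, whereas the other face would drive the tether across the diene π-cloud. The step needs a single π-face and retention of the enone geometry: the first is secured by the lactone lock, the second by low temperature and an aprotic aluminium Lewis acid.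

Step 11
Reactants: 17 (2R,3R,6S,7R)-7-acetyl-6-methylbicyclo[4.3.1]dec-1(9)-ene trans-fused at C2–C3 to a δ-lactone
Product: 18 (1R,2S,3R,6S,7R)-7-acetyl-1-hydroxy-6-methylbicyclo[4.3.1]decane with the same C2–C3 trans-fused δ-lactone
Conditions: Co(acac)2 (20 mol %), PhSiH3, O2 (1 atm), THF–i-PrOH, rt
Reagents that add atoms: dioxygen, O=O
Why: Mukaiyama hydration, in which hydrogen-atom transfer to C9 of the strained trisubstituted bridgehead alkene gives the tertiary bridgehead radical that is trapped by O2 and reduced to the Markovnikov alcohol, the C1 configuration being dictated by the bicyclic cage.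

Step 12
Reactants: 18 (1R,2S,3R,6S,7R)-7-acetyl-1-hydroxy-6-methylbicyclo[4.3.1]decane C2–C3 δ-lactone
Product: 19 (1R,2S,3R,6S,7R)-7-acetoxy-1-hydroxy-6-methylbicyclo[4.3.1]decane with the same C2–C3 trans-fused δ-lactone
Conditions: mCPBA, CH2Cl2, 0 °C → rt
Reagents that add atoms: 3-chloroperbenzoic acid, OOC(=O)c1cccc(Cl)c1
Why: Baeyer–Villiger oxidation, in which the secondary ring carbon C7 migrates in preference to methyl with retention of configuration, should turn the acetyl group into the C7 acetate.

Step 13
Reactants: 19 (1R,2S,3R,6S,7R)-7-acetoxy-1-hydroxy-6-methylbicyclo[4.3.1]decane C2–C3 δ-lactone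
Product: 20 lactol (anomers) of (1R,2S,3R,6S,7R)-1,7-dihydroxy-2-(hydroxymethyl)-6-methyl-3-(2-oxoethyl)bicyclo[4.3.1]decane, hemiacetal oxygen from the C2 CH2OH
Conditions: DIBAL-H (4.5 equiv), CH2Cl2, −78 °C; Rochelle salt
Reagents that add atoms: none
Why: DIBAL-H reduction should stop at the lactol (stable tetrahedral aluminate at −78 °C) and cleave the acetate, which unmasks the C3 acetaldehyde unit in hemiacetal form while C2 stays at the alcohol oxidation level.

Step 14
Reactants: 21 2-methylbut-3-en-2-ol; 22 (E)-but-2-enal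
Product: 23 (2E)-4-hydroxy-4-methylpent-2-enal
Conditions: Hoveyda–Grubbs II (2.5 mol %), CH2Cl2, 40 °C
Reagents that add atoms: none
Why: Cross-metathesis of the hindered tertiary allylic alcohol (which does not homodimerise) with crotonaldehyde should give the E-enal, which has no enolisable position.

Step 15
Reactants: 20 lactol of the C3 (2-oxoethyl) triol; 23 (2E)-4-hydroxy-4-methylpent-2-enal
Product: 24 (2E,4E)-2-[(1R,2S,3S,6S,7R)-1,7-dihydroxy-2-(hydroxymethyl)-6-methylbicyclo[4.3.1]decan-3-yl]-6-hydroxy-6-methylhepta-2,4-dienal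
Conditions: 23 (3 equiv), pyrrolidine (20 mol %), benzoic acid (20 mol %), CH2Cl2, rt
Reagents that add atoms: none
Why: Amine-catalysed cross-aldol (Mannich-type) condensation, in which the enamine of the open aldehyde form of 20 adds 1,2 to the iminium ion of the non-enolisable enal and elimination gives the conjugated dienal, the E geometry of the new trisubstituted alkene being the thermodynamic one.

Step 16
Reactants: 24 (2E,4E)-2-[(1R,2S,3S,6S,7R)-1,7-dihydroxy-2-(hydroxymethyl)-6-methylbicyclo[4.3.1]decan-3-yl]-6-hydroxy-6-methylhepta-2,4-dienal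
Product: 25 (2E,4E)-2-[(1R,2R,3S,6S,7R)-2-formyl-1,7-dihydroxy-6-methylbicyclo[4.3.1]decan-3-yl]-6-hydroxy-6-methylhepta-2,4-dienal
Conditions: TEMPO (10 mol %), PhI(OAc)2 (1.1 equiv), CH2Cl2, rt
Reagents that add atoms: none
Why: TEMPO/PhI(OAc)2 oxidation is selective for the primary alcohol over the hindered secondary and the tertiary alcohols and stops at the aldehyde, so it should deliver the β-hydroxy aldehyde without touching the dienal.

**Compound list**

1 | tert-butyl but-3-enoate | C=CCC(=O)OC(C)(C)C | starting material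
2 | allyl methyl carbonate | C=CCOC(=O)OC | starting material
3 | tert-butyl (3E)-5-[(methoxycarbonyl)oxy]pent-3-enoate | COC(=O)OC/C=C/CC(=O)OC(C)(C)C | intermediate
4 | dimethyl malonate | COC(=O)CC(=O)OC | starting material
5 | dimethyl 2-[(3S)-1-tert-butoxy-1-oxopent-4-en-3-yl]propanedioate | CC(C)(C)OC(=O)C[C@H](C(C(=O)OC)C(=O)OC)C=C | intermediate
6 | tert-butyl (3S)-3-ethenyl-5-hydroxy-4-(hydroxymethyl)pentanoate | CC(C)(C)OC(=O)C[C@H](C(CO)CO)C=C | intermediate
7 | (3S)-3-ethenyl-5-hydroxy-4-(hydroxymethyl)pentanoic acid (dihydroxy acid) | OC(=O)C[C@H](C(CO)CO)C=C | intermediate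
8 | (4S,5S)-4-ethenyl-5-(hydroxymethyl)oxan-2-one (cis lactone) | O=C1C[C@@H](C=C)[C@@H](CO)CO1 | intermediate
9 | (4S,5R)-4-ethenyl-5-(hydroxymethyl)oxan-2-one (trans lactone) | O=C1C[C@@H](C=C)[C@H](CO)CO1 | intermediate
10 | pentane-2,4-dione | CC(=O)CC(C)=O | starting material
11 | (2Z)-4-oxopent-2-en-2-yl trifluoromethanesulfonate | CC(=O)/C=C(/C)OS(=O)(=O)C(F)(F)F | intermediate
12 | bis-borylated alkylborane: 9 with CH2CH2–B(9-BBN) at C4 and CH2O–B(9-BBN) at C5 | O=C1C[C@@H](CCB2C3CCCC2CCC3)[C@H](COB2C3CCCC2CCC3)CO1 | intermediate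
13 | (4R,5R)-5-(hydroxymethyl)-4-[(3Z)-3-methyl-5-oxohex-3-en-1-yl]oxan-2-one | O=C1C[C@@H](CC/C(C)=C\C(C)=O)[C@H](CO)CO1 | intermediate
14 | (3S,4R)-4-[(3Z)-3-methyl-5-oxohex-3-en-1-yl]-6-oxooxane-3-carbaldehyde | O=C1C[C@@H](CC/C(C)=C\C(C)=O)[C@H](C=O)CO1 | intermediate
15 | (4R,5R)-5-ethynyl-4-[(3Z)-3-methyl-5-oxohex-3-en-1-yl]oxan-2-one | O=C1C[C@@H](CC/C(C)=C\C(C)=O)[C@H](C#C)CO1 | intermediate
16 | (4R,5R)-5-(buta-1,3-dien-2-yl)-4-[(3Z)-3-methyl-5-oxohex-3-en-1-yl]oxan-2-one | O=C1C[C@@H](CC/C(C)=C\C(C)=O)[C@H](C(=C)C=C)CO1 | intermediate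
17 | (2R,3R,6S,7R)-7-acetyl-6-methylbicyclo[4.3.1]dec-1(9)-ene trans-fused at C2–C3 to a δ-lactone (C2–CH2–O–CO–CH2–C3); acetyl trans to 6-Me | O=C3C[C@H]1CC[C@@]2(C)CC(=CC[C@H]2C(C)=O)[C@@H]1CO3 | intermediate
18 | (1R,2S,3R,6S,7R)-7-acetyl-1-hydroxy-6-methylbicyclo[4.3.1]decane with the same trans-fused C2–C3 δ-lactone | O=C3C[C@H]1CC[C@@]2(C)C[C@](O)(CC[C@H]2C(C)=O)[C@@H]1CO3 | intermediate
19 | (1R,2S,3R,6S,7R)-7-acetoxy-1-hydroxy-6-methylbicyclo[4.3.1]decane with the same trans-fused C2–C3 δ-lactone | O=C3C[C@H]1CC[C@@]2(C)C[C@](O)(CC[C@H]2OC(C)=O)[C@@H]1CO3 | intermediate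
20 | lactol (anomers) of (1R,2S,3R,6S,7R)-1,7-dihydroxy-2-(hydroxymethyl)-6-methyl-3-(2-oxoethyl)bicyclo[4.3.1]decane | OC3C[C@H]1CC[C@@]2(C)C[C@](O)(CC[C@H]2O)[C@@H]1CO3 | intermediate
21 | 2-methylbut-3-en-2-ol | CC(C)(O)C=C | starting material
22 | (E)-but-2-enal (crotonaldehyde) | C/C=C/C=O | starting material
23 | (2E)-4-hydroxy-4-methylpent-2-enal | CC(C)(O)/C=C/C=O | intermediate
24 | (2E,4E)-2-[(1R,2S,3S,6S,7R)-1,7-dihydroxy-2-(hydroxymethyl)-6-methylbicyclo[4.3.1]decan-3-yl]-6-hydroxy-6-methylhepta-2,4-dienal | CC(C)(O)/C=C/C=C(/C=O)[C@H]1CC[C@@]2(C)C[C@](O)(CC[C@H]2O)[C@@H]1CO | intermediate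
25 | (2E,4E)-2-[(1R,2R,3S,6S,7R)-2-formyl-1,7-dihydroxy-6-methylbicyclo[4.3.1]decan-3-yl]-6-hydroxy-6-methylhepta-2,4-dienal | CC(C)(O)/C=C/C=C(/C=O)[C@H]1CC[C@@]2(C)C[C@](O)(CC[C@H]2O)[C@@H]1C=O | target

**Step count and risks**

Total step count: 16. Longest linear sequence: 14 (steps 1–4, 6–13, 15 and 16).

Steps most likely to fail:

Step 10 (key step). The likely failure is isomerisation of the Z-enone to the E-enone on the Lewis acid before ring closure, together with sluggish cycloaddition of the β,β-disubstituted enone, so that the C7 epimer accompanies the desired adduct. The fallback no longer takes C7 from the dienophile geometry but sets it by substrate-controlled reduction. It sets out from acetate 19, obtained as a C7-epimeric mixture after steps 11 and 12. Acetate methanolysis (K2CO3, MeOH, 0 °C, then TsOH to re-close any opened lactone) would give the hydroxy lactone as C7 epimers F1. Dess–Martin oxidation would give the single C7 ketone F2. NaBH4 (MeOH, −40 °C) should attack along the unhindered axial trajectory, anti to the axial C5 bridge on the neighbouring quaternary C6, and give the equatorial (7R) alcohol F3. DIBAL-H (CH2Cl2, −78 °C) then leads to lactol 20, where the route is rejoined.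

Step 15. The likely failures are self-condensation or 1,4-addition of the enamine, slow release of the aldehyde from the lactol, and reversible oxa-Michael capture of the iminium-activated dienal by the neighbouring hydroxymethyl group. The fallback forms the C=C bond by palladium catalysis instead of carbonyl condensation and sets out from lactol 20. α-Methylenation (aq. CH2O, pyrrolidine, propionic acid, i-PrOH, 45 °C; Mannich/elimination) would give the 2-substituted acrolein F4. A Heck reaction with (E)-4-iodo-2-methylbut-3-en-2-ol (Pd(OAc)2, Bu4NCl, NaHCO3, DMF, rt), with β-hydride elimination toward the new CH2 group, should give the conjugated E,E-dienal and so return to 24.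

Step 8. The likely failures are competing addition of the lithiated diazomethane to the methyl ketone of the enone arm and enolisation of the α-branched aldehyde. The fallback makes the diene by carbonyl methylenation and installs the ketone arm last; it sets out from lactone 9. Dess–Martin oxidation would give the aldehyde F5. Nozaki–Hiyama–Kishi vinylation (vinyl bromide, CrCl2, cat. NiCl2, DMF) would give the allylic alcohol F6 as carbinol epimers. A second Dess–Martin oxidation would give the vinyl ketone F7. Takai–Lombardo methylenation (Zn, CH2Br2, TiCl4, THF–CH2Cl2), to which lactones are inert, would give the dienyl lactone F8. 9-BBN, which hydroborates an isolated vinyl group much faster than a conjugated diene, followed by Suzuki–Miyaura coupling with triflate 11 (PdCl2(dppf), Cs2CO3, DMF–H2O), returns to triene 16 just before the key step.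

Further compounds
F1 | step 10 | 7-hydroxy analogue of 19 as a mixture of C7 epimers (hydroxy lactone) | O=C3C[C@H]1CC[C@@]2(C)C[C@](O)(CCC2O)[C@@H]1CO3
F2 | step 10 | 1-hydroxy-6-methyl-7-oxobicyclo[4.3.1]decane with the trans-fused C2–C3 δ-lactone (C7 ketone) | O=C3C[C@H]1CC[C@@]2(C)C[C@](O)(CCC2=O)[C@@H]1CO3
F3 | step 10 | (7R)-1,7-dihydroxy-6-methylbicyclo[4.3.1]decane with the trans-fused C2–C3 δ-lactone (equatorial alcohol) | O=C3C[C@H]1CC[C@@]2(C)C[C@](O)(CC[C@H]2O)[C@@H]1CO3
F4 | step 15 | 2-[(1R,2S,3S,6S,7R)-1,7-dihydroxy-2-(hydroxymethyl)-6-methylbicyclo[4.3.1]decan-3-yl]prop-2-enal | C=C(C=O)[C@H]1CC[C@@]2(C)C[C@](O)(CC[C@H]2O)[C@@H]1CO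
F5 | step 8 | (3S,4S)-4-ethenyl-6-oxooxane-3-carbaldehyde | O=C1C[C@@H](C=C)[C@H](C=O)CO1
F6 | step 8 | (4S,5S)-4-ethenyl-5-(1-hydroxyprop-2-en-1-yl)oxan-2-one (carbinol epimers) | O=C1C[C@@H](C=C)[C@H](C(O)C=C)CO1
F7 | step 8 | (4S,5S)-4-ethenyl-5-(prop-2-enoyl)oxan-2-one | O=C1C[C@@H](C=C)[C@H](C(=O)C=C)CO1
F8 | step 8 | (4S,5R)-5-(buta-1,3-dien-2-yl)-4-ethenyloxan-2-one | O=C1C[C@@H](C=C)[C@H](C(=C)C=C)CO1
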